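The C2‑symmetric target is cut at both C11=C12 bonds into the C10 trienedial and two copies of one C15 phosphonium salt, so a single stereocentre must be made: C6 of the cyclohexene ring (carotenoid numbering). The route exploits that C6 (carrying H and C7, lying between gem‑dimethyl C1 and C5 of the ring C4=C5 alkene) is the 1,3‑allylic partner of C4. A Wittig–Still [2,3] shift of the tributylstannylmethyl ether of (R)‑2,4,4‑trimethylcyclohex‑2‑en‑1‑ol forms C6–C7, copies the carbinol configuration onto C6 and moves the alkene to C4=C5 in one operation. The precursor is that ether, two steps from the commercial enone.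

Key step: step 3

Assumption: in the CBS reduction the 2‑methylalkenyl arm of enone 1 is taken as the larger carbonyl substituent, as for other 2‑substituted cyclohex‑2‑enones, which assigns the (S)‑catalyst to the (R)‑alcohol.

Step 1
Reactants: 1 2,4,4‑trimethylcyclohex‑2‑en‑1‑one
Product: 2 (1R)‑2,4,4‑trimethylcyclohex‑2‑en‑1‑ol
Conditions: (S)‑Me‑CBS [(3aS)‑1‑methyl‑3,3‑diphenyltetrahydro‑1H,3H‑pyrrolo[1,2‑c][1,3,2]oxazaborole, C18H20BNO] (10 mol %), BH3·SMe2, THF, −20 °C; MeOH, then aqueous work‑up
Reagents that add atoms: none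
Why: Corey–Bakshi–Shibata reduction, in which the ketone binds the catalyst boron anti to its bulkier 2‑methylalkenyl arm and the N‑bound borane delivers hydride to one carbonyl face, so the (S)‑catalyst should set the carbinol carbon (C4 in carotenoid numbering) as R, with 1,2‑reduction much faster than hydroboration of the hindered trisubstituted alkene.

Step 2
Reactants: 2 (1R)‑2,4,4‑trimethylcyclohex‑2‑en‑1‑ol; 3 tributyl(iodomethyl)stannane
Product: 5 tributyl({[(1R)‑2,4,4‑trimethylcyclohex‑2‑en‑1‑yl]oxy}methyl)stannane, via potassium alkoxide 4 (not isolated)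
Conditions: KH, THF, 0 °C to rt; then Bu3SnCH2I, rt
Reagents that add atoms: tributyl(iodomethyl)stannane, CCCC[Sn](CI)(CCCC)CCCC
Why: Williamson etherification of the potassium alkoxide with the activated primary iodide is the standard entry to stannylmethyl ethers and leaves the C–O stereocentre untouched, so the R configuration is carried over.

Step 3
Reactants: 5 tributyl({[(1R)‑2,4,4‑trimethylcyclohex‑2‑en‑1‑yl]oxy}methyl)stannane
Product: 7 (S)‑α‑cyclogeraniol, [(1S)‑2,6,6‑trimethylcyclohex‑2‑en‑1‑yl]methanol, via lithiomethyl ether 6 (not isolated)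
Conditions: n‑BuLi (1.3 equiv), THF, −78 °C; then H2O
Reagents that add atoms: none
Why: Tin–lithium exchange gives the unstabilised α‑alkoxymethyllithium 6, which undergoes a concerted [2,3]‑sigmatropic shift through a five‑membered envelope transition state: the carbanion carbon bonds to the distal alkene carbon (C6, beside gem‑dimethyl C1), the C4–O bond breaks and the π bond moves to C4=C5. The closest known reaction type is the Wittig–Still rearrangement of stannylmethyl ethers of cyclohex‑2‑enols, applied here to a new substrate. No ring is closed; one C–C bond and one stereocentre are formed. The new stereocentre C6 is controlled by the carbinol centre alone, because the tethered CH2 can only reach the ring face that carries the oxygen (suprafacial 1,3‑transfer), so the (R)‑ether should give the (S)‑alcohol. The step needs the [2,3] shift to win over the [1,2] shift and over protonation of 6; the low temperature and the 2‑methyl group, whose allylic strain holds the C–O bond pseudoaxial and aligned with the π system, should secure this. Conversion of a carbanion into a lithium alkoxide makes the shift irreversible and drives bond formation at the hindered carbon, and no acid or enolisable intermediate is present that could move the alkene.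

Step 4
Reactants: 7 (S)‑α‑cyclogeraniol
Product: 8 (S)‑α‑cyclocitral, (1S)‑2,6,6‑trimethylcyclohex‑2‑ene‑1‑carbaldehyde
Conditions: Dess–Martin periodinane, NaHCO3, CH2Cl2, 0 °C to rt; used crude at once
Reagents that add atoms: none
Why: Dess–Martin oxidation of a primary alcohol stops at the aldehyde under buffered, near‑neutral conditions, so the enolisable C6 centre and the β,γ‑alkene should stay in place.

Step 5
Reactants: 8 (S)‑α‑cyclocitral; 9 diethyl (2‑oxopropyl)phosphonate
Product: 10 (S)‑α‑ionone, (3E)‑4‑[(1S)‑2,6,6‑trimethylcyclohex‑2‑en‑1‑yl]but‑3‑en‑2‑one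
Conditions: LiCl, i‑Pr2NEt, MeCN, rt
Reagents that add atoms: diethyl (2‑oxopropyl)phosphonate, CCOP(=O)(CC(C)=O)OCC
Why: Horner–Wadsworth–Emmons olefination under Masamune–Roush conditions, where the lithium‑chelated β‑ketophosphonate is deprotonated by an amine too weak to enolise the hindered aldehyde and the stabilised carbanion gives the (E)‑enone with C6 untouched.

Step 6
Reactants: 10 (S)‑α‑ionone; 11 vinylmagnesium bromide
Product: 12 vinyl‑α‑ionol, (1E)‑3‑methyl‑1‑[(1S)‑2,6,6‑trimethylcyclohex‑2‑en‑1‑yl]penta‑1,4‑dien‑3‑ol (both C3 epimers)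
Conditions: CH2=CHMgBr, THF, −30 to 0 °C; then aq. NH4Cl
Reagents that add atoms: vinylmagnesium bromide, C=C[Mg]Br
Why: Grignard 1,2‑addition to the carbonyl of the enone is fast at low temperature compared with γ‑deprotonation at C6, and the new carbinol centre forms as both epimers, which does not matter because that carbon becomes sp2 in the next step.

Step 7
Reactants: 12 vinyl‑α‑ionol; 13 triphenylphosphine hydrobromide
Product: 14 [(2E,4E)‑3‑methyl‑5‑[(1S)‑2,6,6‑trimethylcyclohex‑2‑en‑1‑yl]penta‑2,4‑dien‑1‑yl]triphenylphosphonium bromide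
Conditions: PPh3·HBr, MeOH, 0 °C to rt; crystallisation
Reagents that add atoms: triphenylphosphine hydrobromide, [Br-].[PH+](c1ccccc1)(c1ccccc1)c1ccccc1
Why: Acid‑mediated allylic transposition (SN1‑type), in which loss of water gives a pentadienyl cation that triphenylphosphine captures at the unhindered primary terminus to give the conjugated salt with the favoured (E)‑C9=C10 bond, the standard C15 salt formation of carotenoid synthesis, with an acid too weak to touch C6 or the ring alkene.

Step 8
Reactants: 14 C15 phosphonium bromide (2.2 equiv); 15 (2E,4E,6E)‑2,7‑dimethylocta‑2,4,6‑trienedial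
Product: 18 (6S,6'S)‑ε,ε‑carotene, via phosphorus ylide 16 (not isolated), via C25 monoaldehyde 17 (not isolated)
Conditions: NaOMe, CH2Cl2/MeOH, 0 °C to rt, dark, Ar; crude heated in heptane at reflux, then crystallised
Reagents that add atoms: (2E,4E,6E)‑2,7‑dimethylocta‑2,4,6‑trienedial, O=C/C(C)=C/C=C/C=C(C)/C=O
Why: Twofold Wittig olefination of the dialdehyde with the allylic ylide forms C11=C12 and C11'=C12'; Z isomers at these sterically hindered disubstituted positions should revert to E on heating, and methoxide is too weak to remove the C6 hydrogens, so the all‑E (6S,6'S) compound should crystallise.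

Compound list
1 | 2,4,4‑trimethylcyclohex‑2‑en‑1‑one | CC1=CC(C)(C)CCC1=O | starting material
2 | (1R)‑2,4,4‑trimethylcyclohex‑2‑en‑1‑ol | CC1=CC(C)(C)CC[C@H]1O | intermediate
3 | tributyl(iodomethyl)stannane | CCCC[Sn](CI)(CCCC)CCCC | starting material
4 | potassium (1R)‑2,4,4‑trimethylcyclohex‑2‑en‑1‑olate (not isolated) | CC1=CC(C)(C)CC[C@H]1[O-].[K+] | intermediate
5 | tributyl({[(1R)‑2,4,4‑trimethylcyclohex‑2‑en‑1‑yl]oxy}methyl)stannane | CC1=CC(C)(C)CC[C@H]1OC[Sn](CCCC)(CCCC)CCCC | intermediate
6 | {[(1R)‑2,4,4‑trimethylcyclohex‑2‑en‑1‑yl]oxy}methyllithium (not isolated) | CC1=CC(C)(C)CC[C@H]1OC[Li] | intermediate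
7 | (S)‑α‑cyclogeraniol, [(1S)‑2,6,6‑trimethylcyclohex‑2‑en‑1‑yl]methanol | CC1=CCCC(C)(C)[C@@H]1CO | intermediate
8 | (S)‑α‑cyclocitral, (1S)‑2,6,6‑trimethylcyclohex‑2‑ene‑1‑carbaldehyde | CC1=CCCC(C)(C)[C@@H]1C=O | intermediate
9 | diethyl (2‑oxopropyl)phosphonate | CCOP(=O)(CC(C)=O)OCC | starting material
10 | (S)‑α‑ionone, (3E)‑4‑[(1S)‑2,6,6‑trimethylcyclohex‑2‑en‑1‑yl]but‑3‑en‑2‑one | CC1=CCCC(C)(C)[C@@H]1/C=C/C(C)=O | intermediate
11 | vinylmagnesium bromide | C=C[Mg]Br | starting material
12 | (1E)‑3‑methyl‑1‑[(1S)‑2,6,6‑trimethylcyclohex‑2‑en‑1‑yl]penta‑1,4‑dien‑3‑ol, both C3 epimers | CC1=CCCC(C)(C)[C@@H]1/C=C/C(C)(O)C=C | intermediate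
13 | triphenylphosphine hydrobromide | [Br-].[PH+](c1ccccc1)(c1ccccc1)c1ccccc1 | starting material
14 | [(2E,4E)‑3‑methyl‑5‑[(1S)‑2,6,6‑trimethylcyclohex‑2‑en‑1‑yl]penta‑2,4‑dien‑1‑yl]triphenylphosphonium bromide | CC1=CCCC(C)(C)[C@@H]1/C=C/C(C)=C/C[P+](c1ccccc1)(c1ccccc1)c1ccccc1.[Br-] | intermediate
15 | (2E,4E,6E)‑2,7‑dimethylocta‑2,4,6‑trienedial | O=C/C(C)=C/C=C/C=C(C)/C=O | starting material
16 | [(2E,4E)‑3‑methyl‑5‑[(1S)‑2,6,6‑trimethylcyclohex‑2‑en‑1‑yl]penta‑2,4‑dien‑1‑ylidene]triphenylphosphorane (not isolated) | CC1=CCCC(C)(C)[C@@H]1/C=C/C(C)=C/C=P(c1ccccc1)(c1ccccc1)c1ccccc1 | intermediate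
17 | 2,7,11‑trimethyl‑13‑[(1S)‑2,6,6‑trimethylcyclohex‑2‑en‑1‑yl]trideca‑2,4,6,8,10,12‑hexaenal, drawn all‑E, formed as an 8E/8Z mixture (not isolated) | CC1=CCCC(C)(C)[C@@H]1/C=C/C(C)=C/C=C/C(C)=C/C=C/C=C(C)/C=O | intermediate
18 | (6S,6'S)‑ε,ε‑carotene | CC1=CCCC(C)(C)[C@@H]1/C=C/C(C)=C/C=C/C(C)=C/C=C/C=C(C)/C=C/C=C(C)/C=C/[C@@H]1C(C)=CCCC1(C)C | target

Total step count: 8. Longest linear sequence: 8 steps (1 to 18; compounds 3, 9, 11, 13 and 15 are purchased).

Steps most likely to fail

Step 3. After tin–lithium exchange the unstabilised carbanion may be protonated or take the [1,2] path instead of bonding to the hindered alkene carbon beside the gem‑dimethyl group, or the chirality transfer may be incomplete. The fallback sets out from alcohol 2 and uses the neutral thermal carbene [2,3] variant (Büchi rearrangement). Heating 2 with N,N‑dimethylformamide dimethyl acetal in xylene at 140–160 °C with removal of methanol should give the mixed amide acetal 1‑methoxy‑N,N‑dimethyl‑1‑{[(1R)‑2,4,4‑trimethylcyclohex‑2‑en‑1‑yl]oxy}methanamine F1. Its alkoxy(amino)carbene should rearrange on the oxygen‑bearing face to the amide (1S)‑N,N,2,6,6‑pentamethylcyclohex‑2‑ene‑1‑carboxamide F2. Reduction of F2 with lithium amidotrihydroborate (LiH2N·BH3, THF) comes back to the route at alcohol 7.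

Step 5. Enolisation of the hindered, α‑branched β,γ‑unsaturated aldehyde during olefination may erode the C6 configuration or move the ring alkene into conjugation, and addition to the neopentyl‑type carbonyl may be slow. The fallback sets out from aldehyde 8 and replaces carbonyl olefination with base by a non‑basic iodo‑olefination and cross‑coupling. Takai reaction (CrCl2, CHI3, THF, 0 °C) should give (6S)‑6‑[(E)‑2‑iodoethenyl]‑1,5,5‑trimethylcyclohex‑1‑ene F3. Stille coupling of F3 with the known reagent (E)‑3‑(tributylstannyl)but‑2‑en‑1‑ol, C/C(=C\CO)[Sn](CCCC)(CCCC)CCCC (Pd(PPh3)4, CuI, DMF, rt), should give (2E,4E)‑3‑methyl‑5‑[(1S)‑2,6,6‑trimethylcyclohex‑2‑en‑1‑yl]penta‑2,4‑dien‑1‑ol F4. PPh3·HBr in MeOH then converts F4 into salt 14, where the route is rejoined (steps 6 and 7 are no longer needed).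

Step 1. Facial discrimination in the catalytic reduction may be insufficient because only the 2‑methyl group differentiates the two carbonyl arms; any wrong enantiomer would end mainly in the meso (6R,6'S) diastereomer of the final product. The fallback sets out from enone 1 and uses resolution instead of asymmetric catalysis. Luche reduction (NaBH4, CeCl3·7H2O, MeOH, 0 °C) should give racemic 2,4,4‑trimethylcyclohex‑2‑en‑1‑ol F5. Acylation with vinyl acetate and Novozym 435 (immobilised Candida antarctica lipase B) in hexane should, by the usual secondary‑alcohol preference of this lipase, give (1R)‑2,4,4‑trimethylcyclohex‑2‑en‑1‑yl acetate F6 and leave (1S)‑2,4,4‑trimethylcyclohex‑2‑en‑1‑ol F7, which is separated. Methanolysis of F6 (K2CO3, MeOH) comes back to the route at alcohol 2.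

Further compounds
F1 | step 3 | 1‑methoxy‑N,N‑dimethyl‑1‑{[(1R)‑2,4,4‑trimethylcyclohex‑2‑en‑1‑yl]oxy}methanamine | CC1=CC(C)(C)CC[C@H]1OC(OC)N(C)C
F2 | step 3 | (1S)‑N,N,2,6,6‑pentamethylcyclohex‑2‑ene‑1‑carboxamide | CC1=CCCC(C)(C)[C@@H]1C(=O)N(C)C
F3 | step 5 | (6S)‑6‑[(E)‑2‑iodoethenyl]‑1,5,5‑trimethylcyclohex‑1‑ene | CC1=CCCC(C)(C)[C@@H]1/C=C/I
F4 | step 5 | (2E,4E)‑3‑methyl‑5‑[(1S)‑2,6,6‑trimethylcyclohex‑2‑en‑1‑yl]penta‑2,4‑dien‑1‑ol | CC1=CCCC(C)(C)[C@@H]1/C=C/C(C)=C/CO
F5 | step 1 | racemic 2,4,4‑trimethylcyclohex‑2‑en‑1‑ol | CC1=CC(C)(C)CCC1O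
F6 | step 1 | (1R)‑2,4,4‑trimethylcyclohex‑2‑en‑1‑yl acetate | CC1=CC(C)(C)CC[C@H]1OC(C)=O
F7 | step 1 | (1S)‑2,4,4‑trimethylcyclohex‑2‑en‑1‑ol | CC1=CC(C)(C)CC[C@@H]1O
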